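Teal holds 0.63 M of solid reagent and red 2.5 M, yet at 80.0 min teal reads 12.6 % left-handed product and red 12.2 %, so within a scatter of 0.3 percentage points the solid charge leaves no visible mark.

| flask | left-handed substrate | right-handed substrate | solid reagent | remark | time |
|---|---|---|---|---|---|
| teal | 0.42 M | 0.42 M | 0.63 M | run made earlier |  |
| red | 0.42 M | 0.42 M | 2.5 M | run made earlier |  |
| grey | 0.21 M | 0.21 M | 1.26 M | run made earlier |  |
| flask | 0.42 M | 0.42 M | 1.26 M |  | 1.5 h |

| run | time / min | left-handed product / % | right-handed product / % |
|---|---|---|---|
| teal | 10.0 | 0.5 | 0.3 |
| teal | 25.0 | 3.5 | 1.8 |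
| teal | 50.0 | 6.9 | 6.3 |
| teal | 80.0 | 12.6 | 11.1 |
| red | 10.0 | 1.0 | 0.3 |
| red | 25.0 | 3.3 | 2.1 |
| red | 50.0 | 7.6 | 6.1 |
| red | 80.0 | 12.2 | 11.1 |
| grey | 6.00 | 0 | 0.4 |
| grey | 12.0 | 1.0 | 1.0 |
| grey | 30.0 | 5.4 | 4.1 |
| grey | 80.0 | 17.8 | 16.5 |

(each reading ± 0.3 percentage points)

- partner is single-handed; left-handed substrate and right-handed substrate are mirror images of each other, charged as a racemate, each of them at the stated concentration
- solid, in amounts per volume of the solution: solid reagent
- the analysis behind the earlier runs scatters by 0.3 percentage points, standard deviation
- at the start none of the solid reagent is in solution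
- an excess is below zero if the other one leads
- the handed part of partner does not stay in what it makes, so the products of the two hands are mirror images too

1. excess of left-handed product over right-handed product in the product at 2.0 min
2. excess of left-handed product over right-handed product in the product at 1.5 h
3. part of the left-handed substrate and right-handed substrate charged together that has reacted at 1.5 h

The excess is not what stays still, though. Red's left-minus-right difference is 1.2 points at 25.0 min and 1.1 points at 80.0 min, while its product keeps growing. So I freeze the gap, the left-handed product minus the right-handed product in percent of both substrates charged, as a quasi-steady state. Averaged over the three runs at 80.0 min, it reads 1.3 points. The excess is then the gap divided by the conversion. Extending the teal and red slopes to 1.5 h, I reckon a conversion of 26.8 % for the flask, hence an excess of 4.84 %.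

The forecast says 30 %, 4.6 % and 27 %, on the reading “It plateaus at about 1.2 percentage points from roughly 25 min in all runs”. Its excess at 1.5 h is lower than mine.

The flask gives 32.9 %, 4.30 % and 26.6 %. With the interconversion of the two products struck out, its excess at 1.5 h is 35.0 %. Its gap, excess times conversion, comes to 1.1 points, against my reading of 1.3 points.

    left-handed substrate ⇌ right-handed substrate (k = 0.00670 s⁻¹)
    partner ⇌ dormant form (K = 0.430, k = 1.50 × 10⁻⁴ s⁻¹)
    partner + left-handed substrate → left-handed product (k = 0.00250 L mol⁻¹ s⁻¹)
    left-handed product ⇌ right-handed product (k = 8.20 × 10⁻⁴ s⁻¹)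
    solid reagent ⇌ partner, rate k5*(cs5 - [partner]) while solid is left; crystals form when [partner] > cs5 (solubility = 0.220 M, k = 2.70 × 10⁻⁴ s⁻¹)
    partner + right-handed substrate → right-handed product (k = 0.00120 L mol⁻¹ s⁻¹)

For the neighbour with 0.50 M of solid reagent, the gap of 1.3 points over the same conversion of 26.8 % gives 4.84 % again. The neighbour computes to 4.30 % at 26.6 % conversion, with 53 % of its charged solid reagent still there, solid or dissolved.

The numbers in the tables were generated by integration with constants of no real substance, and the scatter is random.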